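The route rests on disconnecting the benzene ring (C4a, C5, C6, C7, C8, C8a) together with its fusion bond to ring B (C1–C4). That ring carries oxygen at C5 and C6, the carboxyl at C7 and its only hydrogen at C8, which maps onto a 4,5-dioxygenated 2-pyrone-3-carboxylate plus a terminal alkyne. One thermal operation, intramolecular pyrone–alkyne [4+2] addition followed by loss of CO2, forms C7–C8 and C4a–C8a and closes both rings with all four stereocentres already in place. The precursor 35 is a 6-alkyl pyrone (benzyl ester, two benzyl ethers) whose chain holds C4, C3, C2 and C1 with its ethynyl group, the C12 acetate and the C17 benzyl ether.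

Key step: step 18

Remark: locants follow the target (tetralin C1–C8a, ring A = benzene ring, ring B = C1–C4 ring, side chain C11–C17 with C12 = acetoxymethyl and C17 = hydroxymethyl carbon); both enantiomers of 3-bromo-2-methylpropan-1-ol and of 4-benzyloxazolidin-2-one are assumed to be purchasable.

Step 1
Reactants: 1 (R)-3-bromo-2-methylpropan-1-ol
Product: 2 (R)-[(3-bromo-2-methylpropoxy)methyl]benzene
Conditions: BnOC(=NH)CCl3, TfOH (cat.), CH2Cl2–cyclohexane, 0 °C → rt
Reagents that add atoms: benzyl 2,2,2-trichloroacetimidate, N=C(OCc1ccccc1)C(Cl)(Cl)Cl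
Why: Acid-catalysed trichloroacetimidate O-benzylation avoids base, so the γ-bromo alcohol cannot close to an oxetane and the C16 stereocentre (from the chiral pool) is untouched.

Step 2
Reactants: 2 (R)-[(3-bromo-2-methylpropoxy)methyl]benzene; 3 tert-butyl 4-bromobutanoate
Product: 5 tert-butyl (S)-7-(benzyloxy)-6-methylheptanoate, via Grignard reagent 4 (not isolated)
Conditions: Mg, THF, 45 °C; then 3, Li2CuCl4 (3 mol%), NMP, THF, 0 °C → rt
Reagents that add atoms: none
Why: Kochi–Cahiez copper-catalysed sp3–sp3 cross-coupling of a primary alkyl Grignard reagent with a primary bromide should outrun addition to the hindered tert-butyl ester and forms C14–C15 without involving C16.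

Step 3
Reactants: 5 tert-butyl (S)-7-(benzyloxy)-6-methylheptanoate
Product: 6 (S)-7-(benzyloxy)-6-methylheptanoic acid
Conditions: CF3CO2H, CH2Cl2, rt
Reagents that add atoms: none
Why: Acidolysis of a tert-butyl ester (loss of isobutene) frees the acid, and a benzyl ether is stable to these conditions.

Step 4
Reactants: 6 (S)-7-(benzyloxy)-6-methylheptanoic acid; 7 (R)-4-benzyloxazolidin-2-one
Product: 9 (R)-4-benzyl-3-[(S)-7-(benzyloxy)-6-methylheptanoyl]oxazolidin-2-one, via mixed pivalic anhydride 8 (not isolated)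
Conditions: t-BuCOCl, Et3N, THF, −20 °C; then 7, LiCl, rt
Reagents that add atoms: none
Why: N-Acylation of the oxazolidinone through the mixed pivalic anhydride under LiCl/Et3N activation is the standard strong-base-free way to load an Evans auxiliary.

Step 5
Reactants: 9 (R)-4-benzyl-3-[(S)-7-(benzyloxy)-6-methylheptanoyl]oxazolidin-2-one; 10 tert-butyl bromoacetate
Product: 12 tert-butyl (3S,7S)-3-[(R)-4-benzyl-2-oxooxazolidine-3-carbonyl]-8-(benzyloxy)-7-methyloctanoate, via sodium Z-enolate 11 (not isolated)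
Conditions: NaN(SiMe3)2, THF, −78 °C; then 10, −78 → −40 °C
Reagents that add atoms: none
Why: Evans asymmetric alkylation: the chelated Z-enolate is attacked by the reactive α-bromo ester on the face opposite the benzyl group of the (R)-auxiliary, which sets C11 in the required sense.

Step 6
Reactants: 12 tert-butyl (3S,7S)-3-[(R)-4-benzyl-2-oxooxazolidine-3-carbonyl]-8-(benzyloxy)-7-methyloctanoate
Product: 14 (S)-4-[(S)-5-(benzyloxy)-4-methylpentyl]dihydrofuran-2(3H)-one, via hydroxy ester 13 (not isolated)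
Conditions: LiBH4, MeOH (1 equiv), Et2O, 0 °C; then TsOH·H2O (cat.), toluene, 60 °C
Reagents that add atoms: none
Why: Reductive cleavage of the imide with LiBH4 gives the C12 primary alcohol and returns the auxiliary while the tert-butyl ester survives, and acid-catalysed lactonisation then closes the γ-butyrolactone without touching C11.

Step 7
Reactants: 15 (S)-3-bromo-2-methylpropan-1-ol
Product: 16 (S)-(3-bromo-2-methylpropoxy)(tert-butyl)dimethylsilane
Conditions: t-BuMe2SiCl, imidazole, CH2Cl2, rt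
Reagents that add atoms: tert-butyldimethylsilyl chloride, CC(C)(C)[Si](C)(C)Cl
Why: Imidazole-promoted silylation of a primary alcohol is routine and leaves the C4 stereocentre (from the chiral pool) untouched.

Step 8
Reactants: 16 (S)-(3-bromo-2-methylpropoxy)(tert-butyl)dimethylsilane
Product: 18 (R)-4-[(tert-butyldimethylsilyl)oxy]-3-methylbutan-1-ol, via Grignard reagent 17 (not isolated)
Conditions: Mg, THF, 45 °C; then (CH2O)n, 0 °C → rt
Reagents that add atoms: formaldehyde (used as paraformaldehyde), C=O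
Why: Grignard addition to formaldehyde gives the one-carbon-homologated primary alcohol (new carbon = C2), the silyl ether being inert to the organomagnesium.

Step 9
Reactants: 18 (R)-4-[(tert-butyldimethylsilyl)oxy]-3-methylbutan-1-ol
Product: 19 (R)-tert-butyl(4-iodo-2-methylbutoxy)dimethylsilane
Conditions: I2, PPh3, imidazole, CH2Cl2, 0 °C → rt
Reagents that add atoms: iodine, II
Why: Appel-type iodination converts the primary alcohol into the iodide by SN2 at a non-stereogenic carbon under conditions that spare the silyl ether.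

Step 10
Reactants: 14 (S)-4-[(S)-5-(benzyloxy)-4-methylpentyl]dihydrofuran-2(3H)-one; 19 (R)-tert-butyl(4-iodo-2-methylbutoxy)dimethylsilane
Product: 21 (3S,4S)-4-[(S)-5-(benzyloxy)-4-methylpentyl]-3-{(R)-4-[(tert-butyldimethylsilyl)oxy]-3-methylbutyl}dihydrofuran-2(3H)-one, via lithium enolate 20 (not isolated)
Conditions: LiN(i-Pr)2, THF, −78 °C; then 19, DMPU, −78 → −30 °C
Reagents that add atoms: none
Why: Kinetic alkylation of a γ-butyrolactone lithium enolate with a primary iodide takes place anti to the substituent on the neighbouring ring carbon (C11), so the trans-3,4-disubstituted lactone should form and C1 is set relative to C11.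

Step 11
Reactants: 21 (3S,4S)-4-[(S)-5-(benzyloxy)-4-methylpentyl]-3-{(R)-4-[(tert-butyldimethylsilyl)oxy]-3-methylbutyl}dihydrofuran-2(3H)-one
Product: 22 (3S,4S)-4-[(S)-5-(benzyloxy)-4-methylpentyl]-3-{(R)-4-[(tert-butyldimethylsilyl)oxy]-3-methylbutyl}tetrahydrofuran-2-ol (anomer mixture)
Conditions: i-Bu2AlH (1.1 equiv), CH2Cl2, −78 °C
Reagents that add atoms: none
Why: Partial reduction of a lactone to the lactol with one equivalent of i-Bu2AlH at low temperature is reliable because the aluminium hemiacetal persists until work-up.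

Step 12
Reactants: 22 (3S,4S)-4-[(S)-5-(benzyloxy)-4-methylpentyl]-3-{(R)-4-[(tert-butyldimethylsilyl)oxy]-3-methylbutyl}tetrahydrofuran-2-ol
Product: 23 (2S,3S,6R)-2-[(S)-5-(benzyloxy)-4-methylpentyl]-7-[(tert-butyldimethylsilyl)oxy]-3-ethynyl-6-methylheptan-1-ol
Conditions: MeCOC(N2)P(O)(OMe)2, K2CO3, MeOH, 0 °C → rt
Reagents that add atoms: dimethyl (1-diazo-2-oxopropyl)phosphonate, COP(=O)(OC)C(=[N+]=[N-])C(C)=O
Why: Seyferth–Gilbert homologation with the Ohira–Bestmann reagent acts on the open hydroxy-aldehyde form of the lactol, turning C8a into the terminal alkyne (new carbon = C8) and releasing the C12 hydroxyl, and the mild carbonate base is expected to leave the α-stereocentre C1 intact.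

Step 13
Reactants: 23 (2S,3S,6R)-2-[(S)-5-(benzyloxy)-4-methylpentyl]-7-[(tert-butyldimethylsilyl)oxy]-3-ethynyl-6-methylheptan-1-ol
Product: 24 (2S,3S,6R)-2-[(S)-5-(benzyloxy)-4-methylpentyl]-7-[(tert-butyldimethylsilyl)oxy]-3-ethynyl-6-methylheptyl acetate
Conditions: Ac2O, pyridine, DMAP (cat.), CH2Cl2, 0 °C → rt
Reagents that add atoms: acetic anhydride, CC(=O)OC(C)=O
Why: DMAP-catalysed acetylation of the only free hydroxyl installs the C12 acetate of the target at the point where C12 and C17 are already differentiated.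

Step 14
Reactants: 24 (2S,3S,6R)-2-[(S)-5-(benzyloxy)-4-methylpentyl]-7-[(tert-butyldimethylsilyl)oxy]-3-ethynyl-6-methylheptyl acetate
Product: 27 (2R,5S,6S,10S)-6-(acetoxymethyl)-11-(benzyloxy)-5-ethynyl-2,10-dimethylundecanoic acid, via primary alcohol 25 (not isolated), via aldehyde 26 (not isolated)
Conditions: CrO3, H2SO4, H2O (Jones reagent), acetone, 0 °C → rt
Reagents that add atoms: water, O
Why: Jones oxidation in aqueous acid cleaves the primary silyl ether and oxidises the liberated alcohol through the aldehyde hydrate to the C4a acid, conditions that alkyl acetates, benzyl ethers and terminal alkynes tolerate and under which the rapidly consumed aldehyde should not epimerise at C4.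

Step 15
Reactants: 28 dibenzyl malonate; 29 2-(benzyloxy)acetyl chloride
Product: 30 dibenzyl 2-[2-(benzyloxy)acetyl]malonate
Conditions: MgCl2, Et3N, MeCN, 0 °C → rt
Reagents that add atoms: none
Why: Soft-enolisation C-acylation of a malonate (MgCl2/Et3N, Rathke conditions) stops cleanly at the acylmalonate because the product is held as its chelated magnesium enolate.

Step 16
Reactants: 27 (2R,5S,6S,10S)-6-(acetoxymethyl)-11-(benzyloxy)-5-ethynyl-2,10-dimethylundecanoic acid; 30 dibenzyl 2-[2-(benzyloxy)acetyl]malonate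
Product: 34 benzyl 6-[(2R,5S,6S,10S)-6-(acetoxymethyl)-11-(benzyloxy)-5-ethynyl-10-methylundecan-2-yl]-5-(benzyloxy)-4-hydroxy-2-oxo-2H-pyran-3-carboxylate, via acyl imidazolide 31 (not isolated), via dilithium dianion 32 (not isolated), via open-chain tetracarbonyl ester 33 (not isolated)
Conditions: 27, 1,1'-carbonyldiimidazole, THF, rt; separately 30 (4 equiv), LiN(i-Pr)2 (7.8 equiv), THF, −78 → −40 °C; mix at −78 °C; aq. HCl; then DBU, toluene, 50 °C
Reagents that add atoms: none
Why: Harris–Weiler-type γ-acylation of a 1,3-dicarbonyl dianion: the CH(OBn) carbanion of the tricarbonyl dianion should attack the acyl imidazolide far faster than the alkyl acetate (excess dianion absorbs the imidazole and alkyne protons), and the enolised tetracarbonyl then lactonises onto a malonate ester with loss of benzyl alcohol to give the 4-hydroxy-2-pyrone, C4 being shielded from enolisation because the adjacent 1,3-dicarbonyl is deprotonated first.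

Step 17
Reactants: 34 benzyl 6-[(2R,5S,6S,10S)-6-(acetoxymethyl)-11-(benzyloxy)-5-ethynyl-10-methylundecan-2-yl]-5-(benzyloxy)-4-hydroxy-2-oxo-2H-pyran-3-carboxylate
Product: 35 benzyl 6-[(2R,5S,6S,10S)-6-(acetoxymethyl)-11-(benzyloxy)-5-ethynyl-10-methylundecan-2-yl]-4,5-bis(benzyloxy)-2-oxo-2H-pyran-3-carboxylate
Conditions: BnOH, PPh3, i-PrO2CN=NCO2i-Pr, THF, 0 °C → rt
Reagents that add atoms: benzyl alcohol, OCc1ccccc1
Why: Mitsunobu O-alkylation of the acidic 4-hydroxy-2-pyrone (a vinylogous acid) should give the 4-benzyloxy-2-pyrone under neutral conditions, so neither the acetate nor the pyrone-adjacent stereocentre C4 sees base.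

Step 18
Reactants: 35 benzyl 6-[(2R,5S,6S,10S)-6-(acetoxymethyl)-11-(benzyloxy)-5-ethynyl-10-methylundecan-2-yl]-4,5-bis(benzyloxy)-2-oxo-2H-pyran-3-carboxylate
Product: 37 benzyl (5R,8S)-8-[(2S,6S)-1-acetoxy-7-(benzyloxy)-6-methylheptan-2-yl]-3,4-bis(benzyloxy)-5-methyl-5,6,7,8-tetrahydronaphthalene-2-carboxylate, via bridged bicyclic lactone 36 (not isolated)
Conditions: 1,2-dichlorobenzene (0.01 M, degassed), BHT, 180 °C, sealed tube
Reagents that add atoms: none
Why: On heating, the pyrone serves as the 4π component and the tethered terminal alkyne as the 2π component of an intramolecular [4+2] cycloaddition that gives the bridged 2-oxabicyclo[2.2.2]octadienone 36, which at the same temperature expels CO2 by retro-[4+2] and leaves the benzene ring. The closest known reaction type is the intramolecular 2-pyrone–alkyne Diels–Alder/decarboxylative cycloreversion used to make benzo-fused carbocycles, applied here to a fully oxygenated pyrone. Ring B closes as a six-membered ring through the new C4a–C8a bond because the four-carbon tether C4–C3–C2–C1 links the diene terminus (pyrone C6) to the alkyne, and ring A closes through C7–C8 together with C4a–C8a and becomes aromatic on CO2 loss without any oxidant. No stereocentre is created: C1, C4, C11 and C16 are sp3 carbons outside the reacting π systems under neutral conditions, and the bridgehead configuration of 36 is erased on aromatisation. The only selectivity required is regiochemical and the tether enforces it, since the internal alkyne carbon can reach only pyrone C6 and the terminal CH only pyrone C3, which places the single aromatic hydrogen at C8; high dilution and a radical inhibitor guard against intermolecular cycloaddition and benzyl-ether degradation.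

Step 19
Reactants: 37 benzyl (5R,8S)-8-[(2S,6S)-1-acetoxy-7-(benzyloxy)-6-methylheptan-2-yl]-3,4-bis(benzyloxy)-5-methyl-5,6,7,8-tetrahydronaphthalene-2-carboxylate
Product: 38 (5R,8S)-8-[(2S,6S)-1-acetoxy-7-hydroxy-6-methylheptan-2-yl]-3,4-dihydroxy-5-methyl-5,6,7,8-tetrahydronaphthalene-2-carboxylic acid
Conditions: H2 (1 atm), Pd/C, EtOAc–EtOH, rt
Reagents that add atoms: none
Why: Catalytic hydrogenolysis cleaves the benzyl ester, the two aryl benzyl ethers and the C17 alkyl benzyl ether in one operation, while the acetate, the arene and the benzylic C–H stereocentres C1 and C4 are inert.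

Compound list
1 | (R)-3-bromo-2-methylpropan-1-ol | BrC[C@H](C)CO | starting material
2 | (R)-[(3-bromo-2-methylpropoxy)methyl]benzene | BrC[C@H](C)COCc1ccccc1 | intermediate
3 | tert-butyl 4-bromobutanoate | CC(C)(C)OC(=O)CCCBr | starting material
4 | (R)-[3-(benzyloxy)-2-methylpropyl]magnesium bromide | Br[Mg]C[C@H](C)COCc1ccccc1 | intermediate
5 | tert-butyl (S)-7-(benzyloxy)-6-methylheptanoate | CC(C)(C)OC(=O)CCCC[C@H](C)COCc1ccccc1 | intermediate
6 | (S)-7-(benzyloxy)-6-methylheptanoic acid | OC(=O)CCCC[C@H](C)COCc1ccccc1 | intermediate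
7 | (R)-4-benzyloxazolidin-2-one | O=C1N[C@H](Cc2ccccc2)CO1 | starting material
8 | (S)-7-(benzyloxy)-6-methylheptanoic pivalic anhydride | CC(C)(C)C(=O)OC(=O)CCCC[C@H](C)COCc1ccccc1 | intermediate
9 | (R)-4-benzyl-3-[(S)-7-(benzyloxy)-6-methylheptanoyl]oxazolidin-2-one | O=C(CCCC[C@H](C)COCc1ccccc1)N1[C@H](Cc2ccccc2)COC1=O | intermediate
10 | tert-butyl bromoacetate | CC(C)(C)OC(=O)CBr | starting material
11 | sodium (Z)-enolate of 9 | [Na]O/C(=C\CCC[C@H](C)COCc1ccccc1)N1[C@H](Cc2ccccc2)COC1=O | intermediate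
12 | tert-butyl (3S,7S)-3-[(R)-4-benzyl-2-oxooxazolidine-3-carbonyl]-8-(benzyloxy)-7-methyloctanoate | O=C([C@@H](CCC[C@H](C)COCc1ccccc1)CC(=O)OC(C)(C)C)N1[C@H](Cc2ccccc2)COC1=O | intermediate
13 | tert-butyl (3S,7S)-8-(benzyloxy)-3-(hydroxymethyl)-7-methyloctanoate | OC[C@@H](CCC[C@H](C)COCc1ccccc1)CC(=O)OC(C)(C)C | intermediate
14 | (S)-4-[(S)-5-(benzyloxy)-4-methylpentyl]dihydrofuran-2(3H)-one | O=C1C[C@H](CCC[C@H](C)COCc2ccccc2)CO1 | intermediate
15 | (S)-3-bromo-2-methylpropan-1-ol | BrC[C@@H](C)CO | starting material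
16 | (S)-(3-bromo-2-methylpropoxy)(tert-butyl)dimethylsilane | BrC[C@@H](C)CO[Si](C)(C)C(C)(C)C | intermediate
17 | (S)-{3-[(tert-butyldimethylsilyl)oxy]-2-methylpropyl}magnesium bromide | Br[Mg]C[C@@H](C)CO[Si](C)(C)C(C)(C)C | intermediate
18 | (R)-4-[(tert-butyldimethylsilyl)oxy]-3-methylbutan-1-ol | OCC[C@@H](C)CO[Si](C)(C)C(C)(C)C | intermediate
19 | (R)-tert-butyl(4-iodo-2-methylbutoxy)dimethylsilane | ICC[C@@H](C)CO[Si](C)(C)C(C)(C)C | intermediate
20 | lithium enolate of 14 (lithium (S)-4-[(S)-5-(benzyloxy)-4-methylpentyl]-4,5-dihydrofuran-2-olate) | [Li]OC1=C[C@H](CCC[C@H](C)COCc2ccccc2)CO1 | intermediate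
21 | (3S,4S)-4-[(S)-5-(benzyloxy)-4-methylpentyl]-3-{(R)-4-[(tert-butyldimethylsilyl)oxy]-3-methylbutyl}dihydrofuran-2(3H)-one | O=C1[C@@H](CC[C@@H](C)CO[Si](C)(C)C(C)(C)C)[C@H](CCC[C@H](C)COCc2ccccc2)CO1 | intermediate
22 | (3S,4S)-4-[(S)-5-(benzyloxy)-4-methylpentyl]-3-{(R)-4-[(tert-butyldimethylsilyl)oxy]-3-methylbutyl}tetrahydrofuran-2-ol (anomer mixture, hemiacetal carbon undefined) | OC1[C@@H](CC[C@@H](C)CO[Si](C)(C)C(C)(C)C)[C@H](CCC[C@H](C)COCc2ccccc2)CO1 | intermediate
23 | (2S,3S,6R)-2-[(S)-5-(benzyloxy)-4-methylpentyl]-7-[(tert-butyldimethylsilyl)oxy]-3-ethynyl-6-methylheptan-1-ol | OC[C@@H](CCC[C@H](C)COCc1ccccc1)[C@@H](C#C)CC[C@@H](C)CO[Si](C)(C)C(C)(C)C | intermediate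
24 | (2S,3S,6R)-2-[(S)-5-(benzyloxy)-4-methylpentyl]-7-[(tert-butyldimethylsilyl)oxy]-3-ethynyl-6-methylheptyl acetate | CC(=O)OC[C@@H](CCC[C@H](C)COCc1ccccc1)[C@@H](C#C)CC[C@@H](C)CO[Si](C)(C)C(C)(C)C | intermediate
25 | (2S,3S,6R)-2-[(S)-5-(benzyloxy)-4-methylpentyl]-3-ethynyl-7-hydroxy-6-methylheptyl acetate | CC(=O)OC[C@@H](CCC[C@H](C)COCc1ccccc1)[C@@H](C#C)CC[C@@H](C)CO | intermediate
26 | (2S,3S,6R)-2-[(S)-5-(benzyloxy)-4-methylpentyl]-3-ethynyl-6-methyl-7-oxoheptyl acetate | CC(=O)OC[C@@H](CCC[C@H](C)COCc1ccccc1)[C@@H](C#C)CC[C@@H](C)C=O | intermediate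
27 | (2R,5S,6S,10S)-6-(acetoxymethyl)-11-(benzyloxy)-5-ethynyl-2,10-dimethylundecanoic acid | CC(=O)OC[C@@H](CCC[C@H](C)COCc1ccccc1)[C@@H](C#C)CC[C@@H](C)C(=O)O | intermediate
28 | dibenzyl malonate | O=C(CC(=O)OCc1ccccc1)OCc1ccccc1 | starting material
29 | 2-(benzyloxy)acetyl chloride | O=C(Cl)COCc1ccccc1 | starting material
30 | dibenzyl 2-[2-(benzyloxy)acetyl]malonate | O=C(COCc1ccccc1)C(C(=O)OCc1ccccc1)C(=O)OCc1ccccc1 | intermediate
31 | acyl imidazolide of 27, (2S,3S,6R)-2-[(S)-5-(benzyloxy)-4-methylpentyl]-3-ethynyl-7-(1H-imidazol-1-yl)-6-methyl-7-oxoheptyl acetate | CC(=O)OC[C@@H](CCC[C@H](C)COCc1ccccc1)[C@@H](C#C)CC[C@@H](C)C(=O)n1ccnc1 | intermediate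
32 | dilithium dianion of 30 (bis-enolate, double-bond geometry undefined) | [Li]OC(=COCc1ccccc1)C(C(=O)OCc1ccccc1)=C(O[Li])OCc1ccccc1 | intermediate
33 | dibenzyl 2-[(4R,7S,8S,12S)-8-(acetoxymethyl)-2,13-bis(benzyloxy)-7-ethynyl-4,12-dimethyl-3-oxotridecanoyl]malonate (enolised, CH(OBn) carbon undefined) | CC(=O)OC[C@@H](CCC[C@H](C)COCc1ccccc1)[C@@H](C#C)CC[C@@H](C)C(=O)C(OCc1ccccc1)C(=O)C(C(=O)OCc1ccccc1)C(=O)OCc1ccccc1 | intermediate
34 | benzyl 6-[(2R,5S,6S,10S)-6-(acetoxymethyl)-11-(benzyloxy)-5-ethynyl-10-methylundecan-2-yl]-5-(benzyloxy)-4-hydroxy-2-oxo-2H-pyran-3-carboxylate | CC(=O)OC[C@@H](CCC[C@H](C)COCc1ccccc1)[C@@H](C#C)CC[C@@H](C)C1=C(OCc2ccccc2)C(O)=C(C(=O)OCc2ccccc2)C(=O)O1 | intermediate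
35 | benzyl 6-[(2R,5S,6S,10S)-6-(acetoxymethyl)-11-(benzyloxy)-5-ethynyl-10-methylundecan-2-yl]-4,5-bis(benzyloxy)-2-oxo-2H-pyran-3-carboxylate | CC(=O)OC[C@@H](CCC[C@H](C)COCc1ccccc1)[C@@H](C#C)CC[C@@H](C)C1=C(OCc2ccccc2)C(OCc2ccccc2)=C(C(=O)OCc2ccccc2)C(=O)O1 | intermediate
36 | bridged [4+2] adduct of 35 (2-oxabicyclo[2.2.2]octadienone fused to ring B; either bridgehead diastereomer, bridgeheads undefined) | CC(=O)OC[C@@H](CCC[C@H](C)COCc1ccccc1)[C@@H]1CC[C@@H](C)C23OC(=O)C(C(=O)OCc4ccccc4)(C=C12)C(OCc1ccccc1)=C3OCc1ccccc1 | intermediate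
37 | benzyl (5R,8S)-8-[(2S,6S)-1-acetoxy-7-(benzyloxy)-6-methylheptan-2-yl]-3,4-bis(benzyloxy)-5-methyl-5,6,7,8-tetrahydronaphthalene-2-carboxylate (tetrabenzyl-protected target) | CC(=O)OC[C@@H](CCC[C@H](C)COCc1ccccc1)[C@@H]1CC[C@@H](C)c2c1cc(C(=O)OCc1ccccc1)c(OCc1ccccc1)c2OCc1ccccc1 | intermediate
38 | (5R,8S)-8-[(2S,6S)-1-acetoxy-7-hydroxy-6-methylheptan-2-yl]-3,4-dihydroxy-5-methyl-5,6,7,8-tetrahydronaphthalene-2-carboxylic acid | CC(=O)OC[C@@H](CCC[C@H](C)CO)[C@@H]1CC[C@@H](C)c2c1cc(C(=O)O)c(O)c2O | target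

Total step count: 19.
Longest linear sequence: 15 steps (steps 1–6, 10–14, 16–19); steps 7–9 and step 15 are side branches.

Steps most likely to fail

Step 18. The cycloaddition of the unactivated terminal alkyne may be slower than thermal degradation of the benzyl-rich pyrone (benzyl migration or loss, intermolecular cycloaddition), so that conversion stalls before ring closure. The fallback activates the 2π partner with a traceless halogen and sets out from 35. Bromination of the terminal alkyne with N-bromosuccinimide and AgNO3 (cat.) in acetone should give benzyl 6-[(2R,5S,6S,10S)-6-(acetoxymethyl)-11-(benzyloxy)-5-(bromoethynyl)-10-methylundecan-2-yl]-4,5-bis(benzyloxy)-2-oxo-2H-pyran-3-carboxylate F1. 1-Haloalkynes are known partners in pyrone Diels–Alder benzannulation, and the bromine lone pairs raise the alkyne HOMO toward the ester-bearing pyrone. Thermolysis as in step 18 should then give benzyl (5R,8S)-8-[(2S,6S)-1-acetoxy-7-(benzyloxy)-6-methylheptan-2-yl]-3,4-bis(benzyloxy)-1-bromo-5-methyl-5,6,7,8-tetrahydronaphthalene-2-carboxylate F2 after CO2 loss. Hydrogenolysis of F2 (H2, Pd/C, NaOAc, EtOAc–EtOH) removes the C8 bromine together with the four benzyl groups and comes back to the route at 38.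

Step 16. The second deprotonation of 30 may be incomplete, proton exchange with the alkyne and imidazole may quench the carbanion, or the dianion may add to the acetate, so that the acyl imidazolide is not converted cleanly. The fallback builds the pyrone in two ordinary stages, setting out from 27 through its imidazolide 31. Crossed Claisen condensation with the lithium enolate of benzyl 2-(benzyloxy)acetate (LiN(SiMe3)2, THF, −78 °C) should give benzyl (4R,7S,8S,12S)-8-(acetoxymethyl)-2,13-bis(benzyloxy)-7-ethynyl-4,12-dimethyl-3-oxotridecanoate F3. O-Acylation of its enol with benzyl hydrogen malonate (DCC, DMAP, CH2Cl2) gives benzyl (4R,7S,8S,12S)-8-(acetoxymethyl)-2,13-bis(benzyloxy)-3-{[3-(benzyloxy)-3-oxopropanoyl]oxy}-7-ethynyl-4,12-dimethyltridec-2-enoate (acyloxy group cis to the ester) F4. Dieckmann-type ring closure of the malonate carbanion onto the neighbouring benzyl ester (DBU, THF), with loss of benzyl alcohol, comes back to the route at 34.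

Step 17. Alkylation of the ambident pyronate may take place on the ring carbonyl oxygen (leading to a 2-benzyloxy-4-pyranone), or be suppressed by the hydrogen bond between the 4-hydroxyl and the C3 ester. The fallback acylates instead of alkylating and sets out from 34. Benzyl chloroformate and pyridine (CH2Cl2, 0 °C) should give benzyl 6-[(2R,5S,6S,10S)-6-(acetoxymethyl)-11-(benzyloxy)-5-ethynyl-10-methylundecan-2-yl]-5-(benzyloxy)-4-{[(benzyloxy)carbonyl]oxy}-2-oxo-2H-pyran-3-carboxylate F5, O-acylation of 4-hydroxy-2-pyrones being selective for the 4-oxygen. Thermolysis as in step 18 should give benzyl (5R,8S)-8-[(2S,6S)-1-acetoxy-7-(benzyloxy)-6-methylheptan-2-yl]-4-(benzyloxy)-3-{[(benzyloxy)carbonyl]oxy}-5-methyl-5,6,7,8-tetrahydronaphthalene-2-carboxylate F6. The hydrogenolysis of step 19 then cleaves the benzyl carbonate along with the other benzyl groups and comes back to the route at 38.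

Further compounds
F1 | step 18 | benzyl 6-[(2R,5S,6S,10S)-6-(acetoxymethyl)-11-(benzyloxy)-5-(bromoethynyl)-10-methylundecan-2-yl]-4,5-bis(benzyloxy)-2-oxo-2H-pyran-3-carboxylate | CC(=O)OC[C@@H](CCC[C@H](C)COCc1ccccc1)[C@@H](C#CBr)CC[C@@H](C)C1=C(OCc2ccccc2)C(OCc2ccccc2)=C(C(=O)OCc2ccccc2)C(=O)O1
F2 | step 18 | benzyl (5R,8S)-8-[(2S,6S)-1-acetoxy-7-(benzyloxy)-6-methylheptan-2-yl]-3,4-bis(benzyloxy)-1-bromo-5-methyl-5,6,7,8-tetrahydronaphthalene-2-carboxylate | CC(=O)OC[C@@H](CCC[C@H](C)COCc1ccccc1)[C@@H]1CC[C@@H](C)c2c1c(Br)c(C(=O)OCc1ccccc1)c(OCc1ccccc1)c2OCc1ccccc1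
F3 | step 16 | benzyl (4R,7S,8S,12S)-8-(acetoxymethyl)-2,13-bis(benzyloxy)-7-ethynyl-4,12-dimethyl-3-oxotridecanoate (C2 undefined) | CC(=O)OC[C@@H](CCC[C@H](C)COCc1ccccc1)[C@@H](C#C)CC[C@@H](C)C(=O)C(OCc1ccccc1)C(=O)OCc1ccccc1
F4 | step 16 | benzyl (4R,7S,8S,12S)-8-(acetoxymethyl)-2,13-bis(benzyloxy)-3-{[3-(benzyloxy)-3-oxopropanoyl]oxy}-7-ethynyl-4,12-dimethyltridec-2-enoate (acyloxy cis to ester) | CC(=O)OC[C@@H](CCC[C@H](C)COCc1ccccc1)[C@@H](C#C)CC[C@@H](C)/C(OC(=O)CC(=O)OCc1ccccc1)=C(\OCc1ccccc1)C(=O)OCc1ccccc1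
F5 | step 17 | benzyl 6-[(2R,5S,6S,10S)-6-(acetoxymethyl)-11-(benzyloxy)-5-ethynyl-10-methylundecan-2-yl]-5-(benzyloxy)-4-{[(benzyloxy)carbonyl]oxy}-2-oxo-2H-pyran-3-carboxylate | CC(=O)OC[C@@H](CCC[C@H](C)COCc1ccccc1)[C@@H](C#C)CC[C@@H](C)C1=C(OCc2ccccc2)C(OC(=O)OCc2ccccc2)=C(C(=O)OCc2ccccc2)C(=O)O1
F6 | step 17 | benzyl (5R,8S)-8-[(2S,6S)-1-acetoxy-7-(benzyloxy)-6-methylheptan-2-yl]-4-(benzyloxy)-3-{[(benzyloxy)carbonyl]oxy}-5-methyl-5,6,7,8-tetrahydronaphthalene-2-carboxylate | CC(=O)OC[C@@H](CCC[C@H](C)COCc1ccccc1)[C@@H]1CC[C@@H](C)c2c1cc(C(=O)OCc1ccccc1)c(OC(=O)OCc1ccccc1)c2OCc1ccccc1
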